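**Plan**

- Numbering: C1 allyl-bearing bridgehead, C2=C3(OMe), C4 enone carbonyl, C5 second bridgehead, C6 aryl carbon, C7 methyl carbon, C8 one-carbon keto bridge. Exo means toward C8, endo means toward the C2–C4 bridge.
- Cuts, in retrosynthetic order: C3–OMe and the C2=C3 unsaturation (back to a C4 carbinol), C7–CH3 (back to a C7 carbonyl), C6–aryl (enolate arylation), C4–C5 (aldol), C1–C2 (Michael) and C1–allyl.
- Enabling feature: with C7 as a carbonyl, C1 is the quaternary carbon of a 2,2-disubstituted cyclopentane-1,3-dione (ring C1–C8–C5–C6–C7) whose C7 and C8 carbonyls are enantiotopic. The C4–C5 bond closes ring C1–C2–C3–C4–C5–C8 across it.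
- Forward order: the five-membered ring is purchased, the two chains are attached at C1, the six-membered ring closes in the aldol, then aryl at C6, methyl at C7 and the C3/C4 oxygen pattern follow.
- Stereochemistry: C1 and C5 come from the catalyst-controlled choice between the two ring carbonyls. C6 is set by equilibration of the α-aryl ketone (aryl exo). C7 is set by exo-face hydrogen-atom delivery (methyl endo, trans to aryl).

Key step: step 3

Remark: the sense of induction of the aldol catalyst is assumed (the quinidine-derived pseudoenantiomer would be used if the quinine-derived amine favours the mirror-image ketol), and the C4 carbinol configuration of 6 is immaterial because C4 becomes a carbonyl in step 9.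

**Route**

Step 1
Reactants: 1 cyclopentane-1,3-dione; 2 allyl bromide
Product: 3 2-allylcyclopentane-1,3-dione
Conditions: NaOH (1 equiv), H2O, 23 → 60 °C
Reagents that add atoms: none
Why: C-alkylation of the stabilised dione enolate with a soft allylic halide in water, where hydrogen bonding to the enolate oxygens favours attack through carbon.

Step 2
Reactants: 3 2-allylcyclopentane-1,3-dione; 4 acrolein
Product: 5 2-allyl-2-(3-oxopropyl)cyclopentane-1,3-dione
Conditions: H2O, 23 °C
Reagents that add atoms: none
Why: Michael addition of the acidic 2-substituted 1,3-dione to acrolein runs in water without added base and creates the still prochiral quaternary carbon.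

Step 3
Reactants: 5 2-allyl-2-(3-oxopropyl)cyclopentane-1,3-dione
Product: 6 (1S,4R,5R)-1-allyl-4-hydroxybicyclo[3.2.1]octane-7,8-dione
Conditions: 9-amino-9-deoxy-epi-quinine (20 mol%), CF3CO2H (40 mol%), toluene (0.05 M), 0 → 23 °C
Reagents that add atoms: none
Why: The primary amine condenses reversibly with one ring carbonyl to an enamine whose carbon C5 adds to the aldehyde carbon C4, which is activated by hydrogen bonding to the ammonium site, and hydrolysis of the C8 iminium releases 6 and the catalyst; the closest known reaction type is the amine-catalysed desymmetrising intramolecular aldol of 2,2-disubstituted cyclic 1,3-diones in its bridged variant. Ring C1–C2–C3–C4–C5–C8 closes in a 6-(enolendo)-exo-trig mode, the only one the three-atom tether permits, because attack of the aldehyde α-carbon on a ring carbonyl would need a four-membered ring. C1 and C5 are set together by which of the two enantiotopic carbonyls enters the C–C bond-forming transition state, a choice made by the chiral ammonium ion pair, and the bicyclic geometry allows only one relative arrangement of the two bridgeheads. C4 follows from the chair-like closure with the aldehyde oxygen turned outward (equatorial) and is erased in step 9. The step needs enantiotopic-group selectivity and reaction through the ketone enamine; the symmetry of 5, a primary amine able to condense with the neopentylic ring ketone, and a ketol that cannot dehydrate (bridgehead) should secure both.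

Step 4
Reactants: 6 (1S,4R,5R)-1-allyl-4-hydroxybicyclo[3.2.1]octane-7,8-dione
Product: 7 1-allyl-4-(tert-butyldimethylsilyloxy)bicyclo[3.2.1]octane-7,8-dione
Conditions: t-BuMe2SiCl, imidazole, DMF, 23 °C
Reagents that add atoms: tert-butyldimethylsilyl chloride, CC(C)(C)[Si](C)(C)Cl
Why: Standard silylation of a secondary alcohol, which blocks retro-aldol opening of the β-hydroxy ketone under the basic conditions of step 5.

Step 5
Reactants: 7 1-allyl-4-(tert-butyldimethylsilyloxy)bicyclo[3.2.1]octane-7,8-dione; 8 4-bromo-1,2-dimethoxybenzene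
Product: 11 1-allyl-6-exo-(3,4-dimethoxyphenyl)-4-(tert-butyldimethylsilyloxy)bicyclo[3.2.1]octane-7,8-dione, via sodium enolate of the silyl ether 9 (not isolated), via sodium enolate of the aryl ketone 10 (not isolated)
Conditions: NaN(SiMe3)2 (2.2 equiv), THF, −78 → 0 °C; 8, Pd(P(t-Bu)3)2 (5 mol%, zerovalent palladium), toluene, 50 °C; AcOH; then DBU (0.2 equiv), CH2Cl2, 23 °C
Reagents that add atoms: none
Why: Palladium-catalysed α-arylation of a ketone enolate can occur only at C6, the sole enolisable carbon, a non-nucleophilic amide base spares the non-enolisable 1,3-dione from retro-Claisen cleavage, and protonation followed by DBU equilibration should leave the aryl group exo, away from the C2–C4 bridge and the C4 silyloxy group.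

Step 6
Reactants: 11 1-allyl-6-exo-(3,4-dimethoxyphenyl)-4-(tert-butyldimethylsilyloxy)bicyclo[3.2.1]octane-7,8-dione
Product: 12 1-allyl-6-exo-(3,4-dimethoxyphenyl)-7-methylene-4-(tert-butyldimethylsilyloxy)bicyclo[3.2.1]octan-8-one
Conditions: Zn, CH2Br2, TiCl4, THF, 0 °C (reagent pre-formed); then 11, CH2Cl2, 0 → 23 °C
Reagents that add atoms: dibromomethane, BrCBr
Why: Lombardo methylenation is non-basic and established for enolisable ketones on the two-carbon bridge of bicyclo[3.2.1]octanes, so it should convert the C7 carbonyl from its open exo face, while C8 is screened by the exo aryl group on one face and by the axial hydrogens at C2 and C4 on the other.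

Step 7
Reactants: 12 1-allyl-6-exo-(3,4-dimethoxyphenyl)-7-methylene-4-(tert-butyldimethylsilyloxy)bicyclo[3.2.1]octan-8-one
Product: 13 1-allyl-6-exo-(3,4-dimethoxyphenyl)-7-endo-methyl-4-(tert-butyldimethylsilyloxy)bicyclo[3.2.1]octan-8-one
Conditions: Mn(dpm)3 (10 mol%, trivalent manganese; dpm = 2,2,6,6-tetramethylheptane-3,5-dionate), PhSiH3, t-BuOOH, i-PrOH, 23 °C
Reagents that add atoms: none
Why: Metal-hydride hydrogen-atom transfer (Mukaiyama-type radical hydrogenation) reaches the CH2 terminus of the 1,1-disubstituted alkene much faster than the monosubstituted allyl group (tertiary against secondary radical), and the C7 radical should take its second hydrogen on the convex exo face because the endo face lies under the C2–C4 bridge, which puts methyl endo and trans to the aryl group.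

Step 8
Reactants: 13 1-allyl-6-exo-(3,4-dimethoxyphenyl)-7-endo-methyl-4-(tert-butyldimethylsilyloxy)bicyclo[3.2.1]octan-8-one
Product: 14 1-allyl-6-exo-(3,4-dimethoxyphenyl)-4-hydroxy-7-endo-methylbicyclo[3.2.1]octan-8-one
Conditions: HF·pyridine, THF, 0 → 23 °C
Reagents that add atoms: none
Why: Fluoride-induced Si–O cleavage under buffered acidic conditions avoids the free alkoxide that could open the β-hydroxy ketone by retro-aldol reaction.

Step 9
Reactants: 14 1-allyl-6-exo-(3,4-dimethoxyphenyl)-4-hydroxy-7-endo-methylbicyclo[3.2.1]octan-8-one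
Product: 15 1-allyl-6-exo-(3,4-dimethoxyphenyl)-7-endo-methylbicyclo[3.2.1]octane-4,8-dione
Conditions: Dess–Martin periodinane, CH2Cl2, 23 °C
Reagents that add atoms: none
Why: Dess–Martin oxidation of the secondary alcohol under neutral conditions gives the 1,3-dione, whose only intervening carbon is the bridgehead C5 and which therefore cannot enolise.

Step 10
Reactants: 15 1-allyl-6-exo-(3,4-dimethoxyphenyl)-7-endo-methylbicyclo[3.2.1]octane-4,8-dione
Product: 17 1-allyl-6-exo-(3,4-dimethoxyphenyl)-3-hydroxy-7-endo-methylbicyclo[3.2.1]octane-4,8-dione, via potassium C3=C4 enolate 16 (not isolated)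
Conditions: KN(SiMe3)2, THF, −78 °C; 2-(phenylsulfonyl)-3-phenyloxaziridine, −78 °C; AcOH
Reagents that add atoms: 2-(phenylsulfonyl)-3-phenyloxaziridine, O=S(=O)(c1ccccc1)N1OC1c1ccccc1
Why: Deprotonation is possible only at C3 (C5 is a bridgehead), and oxygen transfer from the N-sulfonyloxaziridine to the enolate (Davis hydroxylation) should give the α-ketol from the face away from the endo methyl group, the C3 configuration being irrelevant.

Step 11
Reactants: 17 1-allyl-6-exo-(3,4-dimethoxyphenyl)-3-hydroxy-7-endo-methylbicyclo[3.2.1]octane-4,8-dione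
Product: 19 1-allyl-6-exo-(3,4-dimethoxyphenyl)-3-hydroxy-7-endo-methylbicyclo[3.2.1]oct-2-ene-4,8-dione, via 3,4,8-trione 18 (not isolated)
Conditions: Dess–Martin periodinane, CH2Cl2, 23 °C
Reagents that add atoms: none
Why: Dess–Martin oxidation of the α-ketol gives the 3,4-dione, which can enolise only toward C2 (enolisation toward C5 would violate Bredt's rule) and should therefore rest as the diosphenol.

Step 12
Reactants: 19 1-allyl-6-exo-(3,4-dimethoxyphenyl)-3-hydroxy-7-endo-methylbicyclo[3.2.1]oct-2-ene-4,8-dione
Product: 20 Kadsurenin D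
Conditions: Me2SO4, K2CO3, acetone, 56 °C
Reagents that add atoms: dimethyl sulfate, COS(=O)(=O)OC
Why: O-alkylation of the acidic diosphenol with a hard methylating agent and carbonate base (Williamson-type enol etherification) gives the methyl enol ether without touching the non-enolisable dione.

**Compound list**

1 | cyclopentane-1,3-dione | O=C1CCC(=O)C1 | starting material
2 | allyl bromide | C=CCBr | starting material
3 | 2-allylcyclopentane-1,3-dione | C=CCC1C(=O)CCC1=O | intermediate
4 | acrolein | C=CC=O | starting material
5 | 2-allyl-2-(3-oxopropyl)cyclopentane-1,3-dione | C=CCC1(CCC=O)C(=O)CCC1=O | intermediate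
6 | (1S,4R,5R)-1-allyl-4-hydroxybicyclo[3.2.1]octane-7,8-dione (hydroxyl equatorial, antiperiplanar to the C5–C8 bond) | C=CC[C@]12CC[C@@H](O)[C@H](C1=O)CC2=O | intermediate
7 | 4-O-tert-butyldimethylsilyl ether of 6 | C=CC[C@]12CC[C@@H](O[Si](C)(C)C(C)(C)C)[C@H](C1=O)CC2=O | intermediate
8 | 4-bromo-1,2-dimethoxybenzene | COc1ccc(Br)cc1OC | starting material
9 | sodium C6=C7 enolate of 7 (not isolated) | C=CC[C@]12CC[C@@H](O[Si](C)(C)C(C)(C)C)[C@H](C1=O)C=C2[O-].[Na+] | intermediate
10 | sodium C6=C7 enolate of 11 (not isolated) | C=CC[C@]12CC[C@@H](O[Si](C)(C)C(C)(C)C)[C@H](C1=O)C(c1ccc(OC)c(OC)c1)=C2[O-].[Na+] | intermediate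
11 | 1-allyl-6-exo-(3,4-dimethoxyphenyl)-4-(tert-butyldimethylsilyloxy)bicyclo[3.2.1]octane-7,8-dione | C=CC[C@]12CC[C@@H](O[Si](C)(C)C(C)(C)C)[C@H](C1=O)[C@H](c1ccc(OC)c(OC)c1)C2=O | intermediate
12 | 7-methylene analogue of 11 (C8 ketone kept) | C=CC[C@]12CC[C@@H](O[Si](C)(C)C(C)(C)C)[C@H](C1=O)[C@H](c1ccc(OC)c(OC)c1)C2=C | intermediate
13 | 6-exo-aryl-7-endo-methyl silyl ether (aryl and methyl trans) | C=CC[C@]12CC[C@@H](O[Si](C)(C)C(C)(C)C)[C@H](C1=O)[C@H](c1ccc(OC)c(OC)c1)[C@H]2C | intermediate
14 | 1-allyl-6-exo-(3,4-dimethoxyphenyl)-4-hydroxy-7-endo-methylbicyclo[3.2.1]octan-8-one | C=CC[C@]12CC[C@@H](O)[C@H](C1=O)[C@H](c1ccc(OC)c(OC)c1)[C@H]2C | intermediate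
15 | 1-allyl-6-exo-(3,4-dimethoxyphenyl)-7-endo-methylbicyclo[3.2.1]octane-4,8-dione | C=CC[C@]12CCC(=O)[C@H](C1=O)[C@H](c1ccc(OC)c(OC)c1)[C@H]2C | intermediate
16 | potassium C3=C4 enolate of 15 (not isolated) | C=CC[C@]12CC=C([O-])[C@H](C1=O)[C@H](c1ccc(OC)c(OC)c1)[C@H]2C.[K+] | intermediate
17 | 3-hydroxy derivative of 15 (hydroxyl on the C8 side; C3 epimer equally usable) | C=CC[C@]12C[C@H](O)C(=O)[C@H](C1=O)[C@H](c1ccc(OC)c(OC)c1)[C@H]2C | intermediate
18 | 1-allyl-6-exo-(3,4-dimethoxyphenyl)-7-endo-methylbicyclo[3.2.1]octane-3,4,8-trione (not isolated) | C=CC[C@]12CC(=O)C(=O)[C@H](C1=O)[C@H](c1ccc(OC)c(OC)c1)[C@H]2C | intermediate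
19 | diosphenol, 3-hydroxy-oct-2-ene-4,8-dione | C=CC[C@]12C=C(O)C(=O)[C@H](C1=O)[C@H](c1ccc(OC)c(OC)c1)[C@H]2C | intermediate
20 | Kadsurenin D, (1S,5S,6R,7R)-1-allyl-6-(3,4-dimethoxyphenyl)-3-methoxy-7-methylbicyclo[3.2.1]oct-2-ene-4,8-dione | C=CC[C@]12C=C(OC)C(=O)[C@H](C1=O)[C@H](c1ccc(OC)c(OC)c1)[C@H]2C | target

**Step count and risks**

Total step count: 12. Longest linear sequence: 12 steps (1 → 20).

Steps most likely to fail:

1. Step 7. The second hydrogen may be delivered to the C7 radical from the endo face, anti to the neighbouring aryl group, which would give the cis isomer. Hydrogen-atom transfer to the allyl group, or migration of the exocyclic double bond into conjugation with the arene, may also compete. The fallback sets out from 11 and comes back at 13, replacing radical hydrogen delivery by an ionic, stepwise reduction.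
   - 11 is returned to its sodium enolate 10 with NaN(SiMe3)2 and trapped with PhNTf2 as the C6=C7 enol triflate F1.
   - Suzuki coupling with trimethylboroxine (Pd(PPh3)4, K2CO3, dioxane, 80 °C) gives the tetrasubstituted styrene F2.
   - Li in NH3/THF at −78 °C should protonate the radical anion at C7 on the convex exo face while C6 is still planar. The benzylic carbanion should then settle with the aryl group exo before it is protonated, giving the trans arrangement.
   - The isolated allyl alkene is inert to these conditions. The C8 ketone is reduced in the same operation, giving the C8 carbinol F3.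
   - Dess–Martin oxidation of F3 gives 13.

2. Step 6. The titanium methylene reagent may attack the bridging C8 carbonyl as well as, or instead of, C7, or the hindered α-aryl ketone may fail to react.

3. Step 5. The arylpalladium intermediate may be diverted into Heck arylation or isomerisation of the allyl group, and the strained non-enolisable 1,3-dione may be opened by base (retro-Claisen) before coupling occurs. The fallback sets out from 7 and comes back at 11, avoiding both palladium and prolonged exposure to base.
   - Enolate 9 is trapped at −78 °C with Me3SiCl as the trimethylsilyl enol ether F4.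
   - F4 is arylated at 23 °C in CH2Cl2 with Cu(OTf)2 (10 mol%) and bis(3,4-dimethoxyphenyl)iodonium triflate F5, a copper-catalysed arylation of a silyl enol ether with a diaryliodonium salt.
   - F5 is made in one operation from 1,2-dimethoxybenzene, I2, mCPBA and TfOH.
   - The same DBU equilibration then gives 11.

Further compounds
F1 | step 7 | C6=C7 enol triflate of 11 | C=CC[C@]12CC[C@@H](O[Si](C)(C)C(C)(C)C)[C@H](C1=O)C(c1ccc(OC)c(OC)c1)=C2OS(=O)(=O)C(F)(F)F
F2 | step 7 | 1-allyl-6-(3,4-dimethoxyphenyl)-7-methyl-4-(tert-butyldimethylsilyloxy)bicyclo[3.2.1]oct-6-en-8-one | C=CC[C@]12CC[C@@H](O[Si](C)(C)C(C)(C)C)[C@H](C1=O)C(c1ccc(OC)c(OC)c1)=C2C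
F3 | step 7 | 8-hydroxy analogue of 13 (hydroxyl over the six-membered ring; C8 epimer equally usable) | C=CC[C@]12CC[C@@H](O[Si](C)(C)C(C)(C)C)[C@H]([C@@H]1O)[C@H](c1ccc(OC)c(OC)c1)[C@H]2C
F4 | step 5 | trimethylsilyl C6=C7 enol ether of 7 | C=CC[C@]12CC[C@@H](O[Si](C)(C)C(C)(C)C)[C@H](C1=O)C=C2O[Si](C)(C)C
F5 | step 5 | bis(3,4-dimethoxyphenyl)iodonium triflate | COc1ccc([I+]c2ccc(OC)c(OC)c2)cc1OC.[O-]S(=O)(=O)C(F)(F)F
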